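Ring A (the filicinic ring, C1–C6) is a β-triketone: C3 is an acyl carbon lying 1,3 to C1 and bonded to C2, which carries the CH2 bridge to chromene ring B. C2–C3 is therefore stored as a dihydrocoumarin lactone closed on the neighbouring phenol oxygen of ring B, and C4–C5–C6–C1 as a 5-ethylisoxazole-4-carboxylate whose isoxazole masks the isobutyryl group. One-pot Claisen acylation (C3–C4, lactone opening) and Dieckmann closure (C1–C2) build ring A in aromatic, isoxazole-fused form and unite both halves. Asymmetric dearomative prenylation then creates the C4 stereocentre, and N–O cleavage with hydrolysis unveils the triketone.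

Key step: step 5

Assumption: the target is treated as one tautomer of a β-triketone, ring A being numbered as a cyclohexa-2,5-dien-1-one (C1 carbonyl, C2 bearing the CH2 bridge, C3–OH, C4 quaternary, C5–OH, C6 bearing the isobutyryl group); in this drawn form C4 is (S).

Step 1
Reactants: 1 phloroglucinol; 2 2-methylpropanoyl chloride
Product: 3 2-methyl-1-(2,4,6-trihydroxyphenyl)propan-1-one
Conditions: AlCl3, PhNO2–CH2Cl2, 0 °C to 25 °C; aq. HCl
Reagents that add atoms: none
Why: Friedel–Crafts C-acylation of the symmetrical, strongly activated triol should stop at the monoketone because the chelated acyl group deactivates the ring.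

Step 2
Reactants: 3 2-methyl-1-(2,4,6-trihydroxyphenyl)propan-1-one; 4 3-methylbut-2-enal
Product: 5 1-(5,7-dihydroxy-2,2-dimethyl-2H-chromen-8-yl)-2-methylpropan-1-one
Conditions: ethylenediammonium diacetate (cat.), toluene, 110 °C
Reagents that add atoms: none
Why: Amine-catalysed Knoevenagel-type condensation at a free ring carbon followed by oxa-6π electrocyclisation (formal [3+3] chromene annulation) should give the 2,2-dimethylchromene; the isomer closed on the hydroxyl next to the acyl group (8-acyl) is separated by chromatography from the 6-acyl isomer.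

Step 3
Reactants: 5 1-(5,7-dihydroxy-2,2-dimethyl-2H-chromen-8-yl)-2-methylpropan-1-one; 6 formaldehyde (charged as paraformaldehyde); 7 Meldrum's acid
Product: 10 dihydrocoumarin lactone 5-hydroxy-8,8-dimethyl-6-(2-methylpropanoyl)-3,4-dihydro-2H,8H-pyrano[2,3-f]chromen-2-one, via methylidene Meldrum's acid 8 (not isolated), via benzyl Meldrum's acid adduct 9 (not isolated)
Conditions: paraformaldehyde, Meldrum's acid (2 equiv), pyridine, 90 °C
Reagents that add atoms: none
Why: Knoevenagel condensation gives 8, the only free ring carbon of 5 (C6) adds to it in a Michael reaction to give 9, and the free 5-hydroxyl then attacks a Meldrum's acid carbonyl with loss of acetone and CO2 to close the lactone; closure on O7 instead would give a lactone that opens to the same phenol in step 5.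

Step 4
Reactants: 11 ethyl 3-oxopentanoate; 12 2-methylpropanal oxime
Product: 15 ethyl 5-ethyl-3-(propan-2-yl)-1,2-oxazole-4-carboxylate, via hydroximoyl chloride 13 (not isolated), via nitrile oxide 14 (not isolated)
Conditions: 12, N-chlorosuccinimide, DMF, 25 °C; then 11, NaOEt, EtOH, 0 °C to 25 °C
Reagents that add atoms: none
Why: Chlorination of the aldoxime gives 13, ethoxide converts it into 14, and regioselective [3+2] cycloaddition–dehydration with the sodium enolate of 11 (nitrile oxide carbon to the α-carbon, oxygen to the ketone carbon) should give the 3,4,5-trisubstituted isoxazole.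

Step 5
Reactants: 15 ethyl 5-ethyl-3-(propan-2-yl)-1,2-oxazole-4-carboxylate; 10 dihydrocoumarin lactone
Product: 17 5-{[5,7-dihydroxy-2,2-dimethyl-8-(2-methylpropanoyl)-2H-chromen-6-yl]methyl}-7-methyl-3-(propan-2-yl)-1,2-benzoxazole-4,6-diol, via ketone 16 (not isolated)
Conditions: 15 (2.1 equiv), LDA (2.2 equiv), THF, −78 °C; add 10 pre-treated with LDA (1.0 equiv); then LDA (2.5 equiv), −78 °C to 25 °C; 1 M aq. HCl
Reagents that add atoms: none
Why: LDA removes a proton only from the CH2 of the 5-ethyl group (lateral metalation: this position is vinylogous to the ester through the isoxazole C5=C4 bond, the 3-isopropyl group is not), and this carbanion (future C4) opens the aryl ester of 10 at its carbonyl carbon (future C3), releasing the ring B phenoxide and giving 16 as its enolate. Further LDA generates the carbanion at the former lactone α-carbon (future C2), which attacks the ester carbon (future C1) in a Dieckmann condensation, and the dione tautomerises to the aromatic diol on acidic work-up. The closest known reaction types are the lateral-metalation Claisen acylation of 5-alkylisoxazole-4-carboxylates and the Claisen–Dieckmann anionic benzannulation of ortho-toluate-type carbanions (Staunton–Weinreb-type annulation). The one ring closure is 6-(enolendo)-exo-trig. No stereocentre is formed, because C4 becomes an aromatic carbon at this stage. The step needs site-selective deprotonation, secured by the isoxazole; attack on the lactone and not on the aryl ketone, secured by the activated aryl ester and the hindered, chelated ketone; and C- rather than O-cyclisation, secured by the more reactive carbon terminus of the dianion and by aromatisation.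

Step 6
Reactants: 17 benzisoxazole diol; 18 3-methylbut-2-en-1-yl acetate
Product: 19 (7S)-5-{[5,7-dihydroxy-2,2-dimethyl-8-(2-methylpropanoyl)-2H-chromen-6-yl]methyl}-6-hydroxy-7-methyl-7-(3-methylbut-2-en-1-yl)-3-(propan-2-yl)-1,2-benzoxazol-4(7H)-one
Conditions: Pd2(dba)3·CHCl3 (2.5 mol %), enantiopure trans-N,N'-bis(2-diphenylphosphinobenzoyl)-1,2-diaminocyclohexane (7.5 mol %), 18 (1.05 equiv), Et3N (1.2 equiv), 1,4-dioxane, 25 °C
Reagents that add atoms: none
Why: Tsuji–Trost asymmetric allylic dearomatisation, in which the 6-phenolate of 17 attacks the CH2 terminus of the π-prenyl complex of divalent palladium through its ortho carbon C7; C7 is the least hindered nucleophilic carbon (methyl against CH2Ar at C5 and in ring B) and is flanked unequally by C6–O and the ring-fusion carbon C7a, as C1 is in a 1-alkyl-2-naphthol, so the chiral ligand pocket should discriminate the two faces and set C7 as (S), while O-prenyl ethers are returned to the ion pair by zerovalent palladium; the ligand enantiomer that furnishes (7S)-19 is the one used.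

Step 7
Reactants: 19 (7S)-prenylated benzisoxazolone
Product: 21 (4S)-2-{[5,7-dihydroxy-2,2-dimethyl-8-(2-methylpropanoyl)-2H-chromen-6-yl]methyl}-3,5-dihydroxy-4-methyl-4-(3-methylbut-2-en-1-yl)-6-(2-methylpropanoyl)cyclohexa-2,5-dien-1-one (CNP0301804.1), via enaminone 20 (not isolated)
Conditions: Mo(CO)6, MeCN–H2O, 80 °C; then 0.5 M aq. HCl–THF, 40 °C
Reagents that add atoms: water, O
Why: Mo(CO)6 should cleave the isoxazole N–O bond reductively without touching the alkenes to give the vinylogous amide 20, whose mild acid hydrolysis releases ammonia and the isobutyryl ketone; the quaternary C4 is not enolisable and keeps its configuration.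

Compound list
1 | phloroglucinol (benzene-1,3,5-triol) | Oc1cc(O)cc(O)c1 | starting material
2 | 2-methylpropanoyl chloride (isobutyryl chloride) | CC(C)C(Cl)=O | starting material
3 | 2-methyl-1-(2,4,6-trihydroxyphenyl)propan-1-one | CC(C)C(=O)c1c(O)cc(O)cc1O | intermediate
4 | 3-methylbut-2-enal | CC(C)=CC=O | starting material
5 | 1-(5,7-dihydroxy-2,2-dimethyl-2H-chromen-8-yl)-2-methylpropan-1-one | CC(C)C(=O)c1c(O)cc(O)c2C=CC(C)(C)Oc12 | intermediate
6 | formaldehyde (charged as paraformaldehyde) | C=O | starting material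
7 | Meldrum's acid (2,2-dimethyl-1,3-dioxane-4,6-dione) | CC1(C)OC(=O)CC(=O)O1 | starting material
8 | 2,2-dimethyl-5-methylidene-1,3-dioxane-4,6-dione | C=C1C(=O)OC(C)(C)OC1=O | intermediate (not isolated)
9 | 5-{[5,7-dihydroxy-2,2-dimethyl-8-(2-methylpropanoyl)-2H-chromen-6-yl]methyl}-2,2-dimethyl-1,3-dioxane-4,6-dione | CC(C)C(=O)c1c(O)c(CC2C(=O)OC(C)(C)OC2=O)c(O)c2C=CC(C)(C)Oc12 | intermediate (not isolated)
10 | 5-hydroxy-8,8-dimethyl-6-(2-methylpropanoyl)-3,4-dihydro-2H,8H-pyrano[2,3-f]chromen-2-one (dihydrocoumarin lactone closed on O5 of 5) | CC(C)C(=O)c1c(O)c2CCC(=O)Oc2c2C=CC(C)(C)Oc12 | intermediate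
11 | ethyl 3-oxopentanoate | CCC(=O)CC(=O)OCC | starting material
12 | 2-methylpropanal oxime | CC(C)C=NO | starting material
13 | N-hydroxy-2-methylpropanimidoyl chloride | CC(C)C(Cl)=NO | intermediate (not isolated)
14 | 2-methylpropanenitrile oxide | CC(C)C#[N+][O-] | intermediate (not isolated)
15 | ethyl 5-ethyl-3-(propan-2-yl)-1,2-oxazole-4-carboxylate | CCOC(=O)c1c(C(C)C)noc1CC | intermediate
16 | ethyl 5-{5-[5,7-dihydroxy-2,2-dimethyl-8-(2-methylpropanoyl)-2H-chromen-6-yl]-3-oxopentan-2-yl}-3-(propan-2-yl)-1,2-oxazole-4-carboxylate | CCOC(=O)c1c(C(C)C)noc1C(C)C(=O)CCc1c(O)c2C=CC(C)(C)Oc2c(C(=O)C(C)C)c1O | intermediate (not isolated)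
17 | 5-{[5,7-dihydroxy-2,2-dimethyl-8-(2-methylpropanoyl)-2H-chromen-6-yl]methyl}-7-methyl-3-(propan-2-yl)-1,2-benzoxazole-4,6-diol | Cc1c(O)c(Cc2c(O)c3C=CC(C)(C)Oc3c(C(=O)C(C)C)c2O)c(O)c2c(C(C)C)noc12 | intermediate
18 | 3-methylbut-2-en-1-yl acetate (prenyl acetate) | CC(C)=CCOC(C)=O | starting material
19 | (7S)-5-{[5,7-dihydroxy-2,2-dimethyl-8-(2-methylpropanoyl)-2H-chromen-6-yl]methyl}-6-hydroxy-7-methyl-7-(3-methylbut-2-en-1-yl)-3-(propan-2-yl)-1,2-benzoxazol-4(7H)-one | CC(C)=CC[C@@]1(C)C(O)=C(Cc2c(O)c3c(c(C(=O)C(C)C)c2O)OC(C)(C)C=C3)C(=O)c2c(C(C)C)noc21 | intermediate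
20 | (4S)-6-(1-amino-2-methylpropylidene)-2-{[5,7-dihydroxy-2,2-dimethyl-8-(2-methylpropanoyl)-2H-chromen-6-yl]methyl}-3-hydroxy-4-methyl-4-(3-methylbut-2-en-1-yl)cyclohex-2-ene-1,5-dione | CC(C)=CC[C@@]1(C)C(O)=C(Cc2c(O)c3c(c(C(=O)C(C)C)c2O)OC(C)(C)C=C3)C(=O)C(=C(N)C(C)C)C1=O | intermediate (not isolated)
21 | (4S)-2-{[5,7-dihydroxy-2,2-dimethyl-8-(2-methylpropanoyl)-2H-chromen-6-yl]methyl}-3,5-dihydroxy-4-methyl-4-(3-methylbut-2-en-1-yl)-6-(2-methylpropanoyl)cyclohexa-2,5-dien-1-one (CNP0301804.1) | CC(C)=CC[C@@]1(C)C(O)=C(Cc2c(O)c3c(c(C(=O)C(C)C)c2O)OC(C)(C)C=C3)C(=O)C(C(=O)C(C)C)=C1O | target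

Total step count: 7.
Longest linear sequence: 6 steps (steps 1, 2, 3, 5, 6 and 7); step 4 supplies the isoxazole branch.

Steps most likely to fail

1. Step 6. The prenyl group may be delivered to the wrong site (a CH2-bearing ring carbon, or oxygen without return to the ion pair), or the ligand may discriminate the two faces of C7 poorly. The fallback sets out from 15 and comes back at 19. It puts the prenyl group in before the annulation and settles the configuration by separation. Lateral deprotonation of 15 with LDA (THF, −78 °C) and alkylation with prenyl bromide would give racemic ethyl 5-(5-methylhex-4-en-2-yl)-3-(propan-2-yl)-1,2-oxazole-4-carboxylate F1. The Claisen–Dieckmann sequence of step 5 with 10 would then pass through the quaternary ketone ethyl 5-{5-[5,7-dihydroxy-2,2-dimethyl-8-(2-methylpropanoyl)-2H-chromen-6-yl]-2-(3-methylbut-2-en-1-yl)-3-oxopentan-2-yl}-3-(propan-2-yl)-1,2-oxazole-4-carboxylate F2 and form the quaternary carbon in the annulation itself, giving the racemic prenylated benzisoxazolone F3. Preparative HPLC on a chiral stationary phase (amylose tris(3,5-dimethylphenylcarbamate)) would separate 19 from its (7R) enantiomer F4.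

2. Step 5. The lateral carbanion may take a proton from the lactone α-CH2 instead of adding to the carbonyl, or the sequence may stop after the first bond (open ketone or O-cyclisation). The fallback sets out from 15 and 5 and comes back at 17. It keeps the same one-pot ring construction but uses the simplest two-carbon acyl donor and forms the CH2 bridge afterwards. Compound 15 (LDA, THF, −78 °C), then ethyl acetate, then more LDA with warming would give, through the methyl ketone ethyl 5-(3-oxobutan-2-yl)-3-(propan-2-yl)-1,2-oxazole-4-carboxylate F5, the diol 7-methyl-3-(propan-2-yl)-1,2-benzoxazole-4,6-diol F6. Separately, 5 and Eschenmoser's salt (dimethylmethylideneammonium iodide; CH2Cl2, 25 °C, aq. NaHCO3 work-up) would give the Mannich base 1-{6-[(dimethylamino)methyl]-5,7-dihydroxy-2,2-dimethyl-2H-chromen-8-yl}-2-methylpropan-1-one F7. Heating F6 with F7 in dioxane at 100 °C should alkylate the only free ring carbon of F6 (C5) with loss of dimethylamine (Mannich-base alkylation, the classical way to the methylene bridge of dimeric acylphloroglucinols) and give 17.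

3. Step 7. Hydrolysis of the doubly conjugated vinylogous amide may be slow, and forcing conditions may add the enol oxygen to the prenyl alkene under acid or scramble the methylene bridge under base. The fallback sets out from 17 and comes back at 21. It unmasks the ketone before the prenyl group is present. Mo(CO)6 (MeCN–H2O, 80 °C) would cleave the N–O bond of 17 to the ortho-hydroxyaryl ketimine 2-{[5,7-dihydroxy-2,2-dimethyl-8-(2-methylpropanoyl)-2H-chromen-6-yl]methyl}-4-(1-imino-2-methylpropyl)-6-methylbenzene-1,3,5-triol F8. Dilute aqueous HCl at 25 °C should hydrolyse F8 to the aromatic ketone 1-(3-{[5,7-dihydroxy-2,2-dimethyl-8-(2-methylpropanoyl)-2H-chromen-6-yl]methyl}-2,4,6-trihydroxy-5-methylphenyl)-2-methylpropan-1-one F9. The palladium-catalysed asymmetric prenylation of step 6 (18, Et3N, same catalyst system, using whichever ligand enantiomer delivers the (4S) product) would then be run on F9 at the methyl-bearing carbon of ring A (dearomative C-prenylation of a C-methyl acylphloroglucinol) and give 21 directly.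

Further compounds
F1 | step 6 | ethyl 5-(5-methylhex-4-en-2-yl)-3-(propan-2-yl)-1,2-oxazole-4-carboxylate (racemic) | CCOC(=O)c1c(C(C)C)noc1C(C)CC=C(C)C
F2 | step 6 | ethyl 5-{5-[5,7-dihydroxy-2,2-dimethyl-8-(2-methylpropanoyl)-2H-chromen-6-yl]-2-(3-methylbut-2-en-1-yl)-3-oxopentan-2-yl}-3-(propan-2-yl)-1,2-oxazole-4-carboxylate (racemic) | CCOC(=O)c1c(C(C)C)noc1C(C)(CC=C(C)C)C(=O)CCc1c(O)c2C=CC(C)(C)Oc2c(C(=O)C(C)C)c1O
F3 | step 6 | racemic 5-{[5,7-dihydroxy-2,2-dimethyl-8-(2-methylpropanoyl)-2H-chromen-6-yl]methyl}-6-hydroxy-7-methyl-7-(3-methylbut-2-en-1-yl)-3-(propan-2-yl)-1,2-benzoxazol-4(7H)-one | CC(C)=CCC1(C)C(O)=C(Cc2c(O)c3c(c(C(=O)C(C)C)c2O)OC(C)(C)C=C3)C(=O)c2c(C(C)C)noc21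
F4 | step 6 | (7R)-5-{[5,7-dihydroxy-2,2-dimethyl-8-(2-methylpropanoyl)-2H-chromen-6-yl]methyl}-6-hydroxy-7-methyl-7-(3-methylbut-2-en-1-yl)-3-(propan-2-yl)-1,2-benzoxazol-4(7H)-one | CC(C)=CC[C@]1(C)C(O)=C(Cc2c(O)c3c(c(C(=O)C(C)C)c2O)OC(C)(C)C=C3)C(=O)c2c(C(C)C)noc21
F5 | step 5 | ethyl 5-(3-oxobutan-2-yl)-3-(propan-2-yl)-1,2-oxazole-4-carboxylate | CCOC(=O)c1c(C(C)C)noc1C(C)C(C)=O
F6 | step 5 | 7-methyl-3-(propan-2-yl)-1,2-benzoxazole-4,6-diol | Cc1c(O)cc(O)c2c(C(C)C)noc12
F7 | step 5 | 1-{6-[(dimethylamino)methyl]-5,7-dihydroxy-2,2-dimethyl-2H-chromen-8-yl}-2-methylpropan-1-one | CC(C)C(=O)c1c(O)c(CN(C)C)c(O)c2C=CC(C)(C)Oc12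
F8 | step 7 | 2-{[5,7-dihydroxy-2,2-dimethyl-8-(2-methylpropanoyl)-2H-chromen-6-yl]methyl}-4-(1-imino-2-methylpropyl)-6-methylbenzene-1,3,5-triol | Cc1c(O)c(Cc2c(O)c3C=CC(C)(C)Oc3c(C(=O)C(C)C)c2O)c(O)c(C(=N)C(C)C)c1O
F9 | step 7 | 1-(3-{[5,7-dihydroxy-2,2-dimethyl-8-(2-methylpropanoyl)-2H-chromen-6-yl]methyl}-2,4,6-trihydroxy-5-methylphenyl)-2-methylpropan-1-one | Cc1c(O)c(Cc2c(O)c3C=CC(C)(C)Oc3c(C(=O)C(C)C)c2O)c(O)c(C(=O)C(C)C)c1O
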